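**Plan**

1. Retrosynthesis: the target is cut first at the alkyl ester between the ring A carbinol oxygen and the middle hydroxybutanoate carbonyl, then at the two hindered aryl ester C(=O)–O bonds, at the ring B ArCH2–C(=O) bond, and last in ring A at C1–C6 and C3–C4.
2. Enabling feature: ring A has its carboxyl on C1, oxygens on C2 and C4 and the side chain on C6. In the 2,4-dioxocyclohexane form, C1–C2–C3 is an acetoacetate and C4–C5–C6 an enoate, and the C1 ester is a β-keto ester that can exchange its alcohol through an acylketene, which the di-ortho-substituted benzoate cannot do.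
3. Forward, ring A: a Michael–Dieckmann annulation gives the saturated dione tert-butyl ester, a thermal ester swap brings in benzyl (R)-3-hydroxybutanoate, and only then follow aromatization, benzylation and desilylation.
4. Forward, ring B: orsellinic acid is esterified by Mitsunobu reaction with (S)-pent-4-en-2-ol (a masked hydroxybutanoate without acidic α-hydrogens), benzylated, acylated at the benzylic methyl with a Weinreb amide, and the alkene is cleaved to the acid.
5. The two halves are joined by carbodiimide esterification, and one hydrogenolysis removes all six benzyl groups.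
6. Stereochemistry: all four centres are (R) and come from the chiral pool, three from (R)-3-hydroxybutanoate with retention and one from (S)-pent-4-en-2-ol by Mitsunobu inversion.

Key step: step 4

Remark: the four stereocentres of the target are read from the SMILES as (R); sodium (R)-3-hydroxybutanoate, (S)-pent-4-en-2-ol and 2,4-dihydroxy-6-methylbenzoic acid are taken as purchasable, and tert-butyldiphenylsilyl is chosen as the side-chain protecting group of the key-step precursor and product.

**Route**

Step 1
Reactants: 1 methyl (R)-3-hydroxybutanoate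
Product: 2 methyl (R)-3-(tert-butyldiphenylsilyloxy)butanoate
Conditions: t-BuPh2SiCl, imidazole, DMF, rt
Reagents that add atoms: tert-butyl(chloro)diphenylsilane, CC(C)(C)[Si](Cl)(c1ccccc1)c1ccccc1
Why: Imidazole-promoted silylation of a secondary alcohol leaves the stereocentre untouched, and this silyl ether is chosen because it should withstand alkoxide, 110 °C and the transiently acidic aromatization medium.

Step 2
Reactants: 2 methyl (R)-3-(tert-butyldiphenylsilyloxy)butanoate
Product: 3 (R)-3-(tert-butyldiphenylsilyloxy)butanal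
Conditions: i-Bu2AlH, CH2Cl2, −78 °C; aq. potassium sodium tartrate
Reagents that add atoms: none
Why: Half-reduction of a methyl ester with i-Bu2AlH at −78 °C stops at the aluminium hemiacetal, which releases the aldehyde only on work-up; the β-stereocentre is not enolizable.

Step 3
Reactants: 3 (R)-3-(tert-butyldiphenylsilyloxy)butanal; 4 triethyl phosphonoacetate
Product: 5 ethyl (R,E)-5-(tert-butyldiphenylsilyloxy)hex-2-enoate
Conditions: LiCl, DBU, MeCN, 0 °C → rt
Reagents that add atoms: none
Why: Horner–Wadsworth–Emmons olefination under Masamune–Roush conditions should give the E-enoate while the mild amine base avoids β-elimination of the silyloxy aldehyde.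

Step 4
Reactants: 5 ethyl (R,E)-5-(tert-butyldiphenylsilyloxy)hex-2-enoate; 6 tert-butyl acetoacetate
Product: 8 tert-butyl 2,4-dioxo-6-[(2R)-2-(tert-butyldiphenylsilyloxy)propyl]cyclohexane-1-carboxylate, via Michael adduct 7 (not isolated)
Conditions: KOt-Bu (0.2 equiv), t-BuOH/THF, 40 °C; then KOt-Bu (1.2 equiv), 70 °C; cold 1 M HCl to pH 3
Reagents that add atoms: none
Why: Catalytic tert-butoxide generates the doubly stabilized enolate of 6, whose central carbon adds 1,4 to C3 of enoate 5 (future C1–C6 bond) to give 7; once 5 is consumed, a full equivalent of tert-butoxide lets the acetyl methyl enolate form by proton exchange and attack the ethyl ester carbonyl with loss of ethoxide (future C3–C4 bond). The closest known reaction is the classical Michael–Dieckmann synthesis of dihydroorsellinates and dihydro-olivetolates from acetoacetates and crotonate or oct-2-enoate esters. The ring closes by a 6-(enolexo)-exo-trig Claisen (Dieckmann) condensation, the only closure open to 7 because every other enolate/carbonyl pairing would give a four-membered ring, and it is driven to completion by deprotonation of the product to its vinylogous carboxylate. Ring carbons C1 and C6 form without control as an equilibrating, largely enolized epimer mixture and both become sp2 on aromatization, while the (R)-carbinol centre lies outside every enolizable position and is carried through unchanged. The selectivity needed is conjugate addition over γ-deprotonation of 5 with vinylogous loss of silyloxide; the 1,3-dicarbonyl acidity of 6 secures it, because the soft nucleophile can be generated with catalytic base and the enoate is consumed before strong base is present, and tert-butanol as solvent cannot exchange the tert-butyl ester needed for step 6.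

Step 5
Reactants: 9 sodium (R)-3-hydroxybutanoate
Product: 10 benzyl (R)-3-hydroxybutanoate
Conditions: BnBr, DMF, rt
Reagents that add atoms: benzyl bromide, BrCc1ccccc1
Why: SN2 alkylation of the carboxylate in a dipolar aprotic solvent leaves the free secondary hydroxyl and its configuration untouched.

Step 6
Reactants: 8 tert-butyl 2,4-dioxo-6-[(2R)-2-(tert-butyldiphenylsilyloxy)propyl]cyclohexane-1-carboxylate; 10 benzyl (R)-3-hydroxybutanoate
Product: 12 benzyl (3R)-3-({2,4-dioxo-6-[(2R)-2-(tert-butyldiphenylsilyloxy)propyl]cyclohexane-1-carbonyl}oxy)butanoate, via acylketene 11 (not isolated)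
Conditions: toluene, 110 °C, t-BuOH distilled off
Reagents that add atoms: none
Why: Thermal transesterification of an enolizable tert-butyl β-keto ester proceeds by loss of tert-butanol from the C1 ester/C2 enol to acylketene 11, whose unhindered sp carbon is acylated by the secondary alcohol 10 at oxygen with retention, and the absence of base protects the new β-acyloxy ester from elimination.

Step 7
Reactants: 12 benzyl (3R)-3-({2,4-dioxo-6-[(2R)-2-(tert-butyldiphenylsilyloxy)propyl]cyclohexane-1-carbonyl}oxy)butanoate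
Product: 13 benzyl (3R)-3-({2,4-dihydroxy-6-[(2R)-2-(tert-butyldiphenylsilyloxy)propyl]benzoyl}oxy)butanoate
Conditions: I2 (0.2 equiv), DMSO, 80 °C
Reagents that add atoms: none
Why: Iodine-catalysed dehydrogenative aromatization of an enolized cyclohexane-1,3-dione: reversible α-iodination funnels to the C1 or C5 iodide, which loses HI across C6 and tautomerizes to the resorcylate, while DMSO reoxidizes HI so the medium stays mild enough for the benzyl ester and silyl ether, and both ring epimers converge on one product.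

Step 8
Reactants: 13 benzyl (3R)-3-({2,4-dihydroxy-6-[(2R)-2-(tert-butyldiphenylsilyloxy)propyl]benzoyl}oxy)butanoate
Product: 14 benzyl (3R)-3-({2,4-bis(benzyloxy)-6-[(2R)-2-(tert-butyldiphenylsilyloxy)propyl]benzoyl}oxy)butanoate
Conditions: BnBr, K2CO3, Bu4NI (cat.), DMF, 45 °C
Reagents that add atoms: benzyl bromide, BrCc1ccccc1
Why: Williamson etherification of both phenols with a carbonate base that is too weak to trigger E1cB loss of the benzoate from the β-acyloxy ester; the chelated C2 hydroxyl is the reason for gentle warming.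

Step 9
Reactants: 14 benzyl (3R)-3-({2,4-bis(benzyloxy)-6-[(2R)-2-(tert-butyldiphenylsilyloxy)propyl]benzoyl}oxy)butanoate
Product: 15 benzyl (3R)-3-({2,4-bis(benzyloxy)-6-[(2R)-2-hydroxypropyl]benzoyl}oxy)butanoate
Conditions: HF·pyridine, pyridine/THF, 0 °C → rt
Reagents that add atoms: none
Why: Fluoride-driven Si–O cleavage under pyridine-buffered, slightly acidic conditions never generates the free alkoxide, so six-membered lactonization onto the neighbouring hindered aryl ester should stay slow, and the alcohol is taken into step 17 at once.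

Step 10
Reactants: 1 methyl (R)-3-hydroxybutanoate
Product: 16 methyl (R)-3-(benzyloxy)butanoate
Conditions: BnOC(=NH)CCl3, TfOH (cat.), CH2Cl2/cyclohexane, 0 °C → rt
Reagents that add atoms: benzyl 2,2,2-trichloroacetimidate, N=C(OCc1ccccc1)C(Cl)(Cl)Cl
Why: Acid-catalysed benzylation by the trichloroacetimidate method alkylates the hydroxyl without base, so the β-hydroxy ester can neither eliminate nor lose its configuration.

Step 11
Reactants: 16 methyl (R)-3-(benzyloxy)butanoate
Product: 17 (R)-3-(benzyloxy)-N-methoxy-N-methylbutanamide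
Conditions: MeNH(OMe)·HCl, i-PrMgCl, THF, −20 °C → 0 °C
Reagents that add atoms: N,O-dimethylhydroxylamine hydrochloride, CNOC.Cl
Why: Direct aminolysis of the ester by the chloromagnesium amide of N,O-dimethylhydroxylamine (Weinreb amide formation) works at low temperature, where the weakly basic amide does not expel the β-benzyloxy group.

Step 12
Reactants: 18 2,4-dihydroxy-6-methylbenzoic acid (orsellinic acid); 19 (S)-pent-4-en-2-ol
Product: 20 (2R)-pent-4-en-2-yl 2,4-dihydroxy-6-methylbenzoate
Conditions: PPh3, DIAD, THF, 0 °C → rt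
Reagents that add atoms: none
Why: Mitsunobu esterification forms the bond at the alcohol carbon and so bypasses the hindered acyl carbon; the salicylic-type carboxylate, more acidic than either phenol, displaces the activated alcohol with inversion, turning the (S)-alcohol into the (R)-ester.

Step 13
Reactants: 20 (2R)-pent-4-en-2-yl 2,4-dihydroxy-6-methylbenzoate
Product: 21 (2R)-pent-4-en-2-yl 2,4-bis(benzyloxy)-6-methylbenzoate
Conditions: BnBr, K2CO3, DMF, 60 °C
Reagents that add atoms: benzyl bromide, BrCc1ccccc1
Why: Williamson etherification gives phenol ethers that tolerate the amide base of step 14 and fall in the final hydrogenolysis.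

Step 14
Reactants: 21 (2R)-pent-4-en-2-yl 2,4-bis(benzyloxy)-6-methylbenzoate; 17 (R)-3-(benzyloxy)-N-methoxy-N-methylbutanamide
Product: 23 (2R)-pent-4-en-2-yl 2,4-bis(benzyloxy)-6-[(4R)-4-(benzyloxy)-2-oxopentyl]benzoate, via benzylic lithium species 22 (not isolated)
Conditions: LiN(i-Pr)2 (2.1 equiv), THF, −78 °C; then 17, −78 °C; sat. aq. NH4Cl
Reagents that add atoms: none
Why: Lateral lithiation of the ortho-toluate followed by acylation with a Weinreb amide, whose chelated tetrahedral adduct prevents over-addition and keeps the acidic benzyl ketone masked until the cold quench; the pentenyl ester has no acidic α-hydrogens, which is why the hydroxybutanoate is carried as an alkene at this stage.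

Step 15
Reactants: 23 (2R)-pent-4-en-2-yl 2,4-bis(benzyloxy)-6-[(4R)-4-(benzyloxy)-2-oxopentyl]benzoate
Product: 24 (2R)-4-oxobutan-2-yl 2,4-bis(benzyloxy)-6-[(4R)-4-(benzyloxy)-2-oxopentyl]benzoate
Conditions: OsO4 (cat.), NaIO4, 2,6-lutidine, dioxane/H2O, rt
Reagents that add atoms: sodium periodate, [Na+].[O-]I(=O)(=O)=O, the terminal source of the aldehyde oxygen, relayed by osmium tetroxide, O=[Os](=O)(=O)=O
Why: Lemieux–Johnson cleavage (catalytic dihydroxylation, periodate glycol scission) of the only alkene, with 2,6-lutidine to suppress over-oxidation; benzyl ethers, ketone and esters are inert, and the crude aldehyde is used directly.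

Step 16
Reactants: 24 (2R)-4-oxobutan-2-yl 2,4-bis(benzyloxy)-6-[(4R)-4-(benzyloxy)-2-oxopentyl]benzoate
Product: 25 (3R)-3-({2,4-bis(benzyloxy)-6-[(4R)-4-(benzyloxy)-2-oxopentyl]benzoyl}oxy)butanoic acid
Conditions: NaClO2, NaH2PO4, 2-methyl-2-butene, t-BuOH/H2O, 0 °C → rt
Reagents that add atoms: sodium chlorite, [Na+].[O-]Cl=O
Why: Pinnick oxidation at buffered, weakly acidic pH converts the aldehyde to the acid without β-elimination of the aroyloxy group, and the alkene scavenger removes hypochlorous acid before it can chlorinate the electron-rich ring.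

Step 17
Reactants: 15 benzyl (3R)-3-({2,4-bis(benzyloxy)-6-[(2R)-2-hydroxypropyl]benzoyl}oxy)butanoate; 25 (3R)-3-({2,4-bis(benzyloxy)-6-[(4R)-4-(benzyloxy)-2-oxopentyl]benzoyl}oxy)butanoic acid
Product: 26 benzyl (3R)-3-{[2,4-bis(benzyloxy)-6-((2R)-2-{[(3R)-3-({2,4-bis(benzyloxy)-6-[(4R)-4-(benzyloxy)-2-oxopentyl]benzoyl}oxy)butanoyl]oxy}propyl)benzoyl]oxy}butanoate
Conditions: EDC·HCl, DMAP (0.3 equiv), CH2Cl2, 0 °C → rt
Reagents that add atoms: none
Why: Steglich esterification of an unhindered alkyl carboxylic acid with the secondary alcohol, a coupling type routine for 3-acyloxybutanoic acids in oligo(3-hydroxybutanoate) chemistry; low temperature and substoichiometric DMAP limit crotonate formation, and acylation at oxygen retains the carbinol configuration.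

Step 18
Reactants: 26 benzyl (3R)-3-{[2,4-bis(benzyloxy)-6-((2R)-2-{[(3R)-3-({2,4-bis(benzyloxy)-6-[(4R)-4-(benzyloxy)-2-oxopentyl]benzoyl}oxy)butanoyl]oxy}propyl)benzoyl]oxy}butanoate
Product: 27 hansforester I, (3R)-3-{[2-((2R)-2-{[(3R)-3-({2,4-dihydroxy-6-[(4R)-4-hydroxy-2-oxopentyl]benzoyl}oxy)butanoyl]oxy}propyl)-4,6-dihydroxybenzoyl]oxy}butanoic acid
Conditions: H2 (1 atm), Pd(OH)2/C, EtOAc/EtOH, rt
Reagents that add atoms: none
Why: Heterogeneous palladium-catalysed hydrogenolysis should cleave the four aryl benzyl ethers, the alkyl benzyl ether and the benzyl ester in one neutral operation, while the three remaining esters, the non-conjugated ketone and the four stereocentres (none at a benzylic C–O bond) are untouched.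

**Compound list**

1 | methyl (R)-3-hydroxybutanoate | C[C@@H](O)CC(=O)OC | starting material
2 | methyl (R)-3-(tert-butyldiphenylsilyloxy)butanoate | C[C@@H](O[Si](c1ccccc1)(c1ccccc1)C(C)(C)C)CC(=O)OC | intermediate
3 | (R)-3-(tert-butyldiphenylsilyloxy)butanal | C[C@@H](O[Si](c1ccccc1)(c1ccccc1)C(C)(C)C)CC=O | intermediate
4 | triethyl phosphonoacetate | CCOC(=O)CP(=O)(OCC)OCC | starting material
5 | ethyl (R,E)-5-(tert-butyldiphenylsilyloxy)hex-2-enoate | CCOC(=O)/C=C/C[C@@H](C)O[Si](c1ccccc1)(c1ccccc1)C(C)(C)C | intermediate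
6 | tert-butyl acetoacetate | CC(=O)CC(=O)OC(C)(C)C | starting material
7 | 1-tert-butyl 5-ethyl 2-acetyl-3-[(2R)-2-(tert-butyldiphenylsilyloxy)propyl]pentanedioate (Michael adduct, epimer mixture) | CCOC(=O)CC(C[C@@H](C)O[Si](c1ccccc1)(c1ccccc1)C(C)(C)C)C(C(C)=O)C(=O)OC(C)(C)C | intermediate
8 | tert-butyl 2,4-dioxo-6-[(2R)-2-(tert-butyldiphenylsilyloxy)propyl]cyclohexane-1-carboxylate (C1/C6 epimer mixture) | CC(C)(C)OC(=O)C1C(=O)CC(=O)CC1C[C@@H](C)O[Si](c1ccccc1)(c1ccccc1)C(C)(C)C | intermediate
9 | sodium (R)-3-hydroxybutanoate | C[C@@H](O)CC(=O)[O-].[Na+] | starting material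
10 | benzyl (R)-3-hydroxybutanoate | C[C@@H](O)CC(=O)OCc1ccccc1 | intermediate
11 | 4-(oxomethylidene)-5-[(2R)-2-(tert-butyldiphenylsilyloxy)propyl]cyclohexane-1,3-dione (acylketene) | O=C=C1C(=O)CC(=O)CC1C[C@@H](C)O[Si](c1ccccc1)(c1ccccc1)C(C)(C)C | intermediate
12 | benzyl (3R)-3-({2,4-dioxo-6-[(2R)-2-(tert-butyldiphenylsilyloxy)propyl]cyclohexane-1-carbonyl}oxy)butanoate | C[C@H](CC(=O)OCc1ccccc1)OC(=O)C1C(=O)CC(=O)CC1C[C@@H](C)O[Si](c1ccccc1)(c1ccccc1)C(C)(C)C | intermediate
13 | benzyl (3R)-3-({2,4-dihydroxy-6-[(2R)-2-(tert-butyldiphenylsilyloxy)propyl]benzoyl}oxy)butanoate | C[C@H](CC(=O)OCc1ccccc1)OC(=O)c1c(O)cc(O)cc1C[C@@H](C)O[Si](c1ccccc1)(c1ccccc1)C(C)(C)C | intermediate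
14 | benzyl (3R)-3-({2,4-bis(benzyloxy)-6-[(2R)-2-(tert-butyldiphenylsilyloxy)propyl]benzoyl}oxy)butanoate | C[C@H](CC(=O)OCc1ccccc1)OC(=O)c1c(OCc2ccccc2)cc(OCc2ccccc2)cc1C[C@@H](C)O[Si](c1ccccc1)(c1ccccc1)C(C)(C)C | intermediate
15 | benzyl (3R)-3-({2,4-bis(benzyloxy)-6-[(2R)-2-hydroxypropyl]benzoyl}oxy)butanoate | C[C@H](CC(=O)OCc1ccccc1)OC(=O)c1c(OCc2ccccc2)cc(OCc2ccccc2)cc1C[C@@H](C)O | intermediate
16 | methyl (R)-3-(benzyloxy)butanoate | C[C@@H](OCc1ccccc1)CC(=O)OC | intermediate
17 | (R)-3-(benzyloxy)-N-methoxy-N-methylbutanamide | C[C@@H](OCc1ccccc1)CC(=O)N(C)OC | intermediate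
18 | 2,4-dihydroxy-6-methylbenzoic acid (orsellinic acid) | Cc1cc(O)cc(O)c1C(=O)O | starting material
19 | (S)-pent-4-en-2-ol | C=CC[C@H](C)O | starting material
20 | (2R)-pent-4-en-2-yl 2,4-dihydroxy-6-methylbenzoate | Cc1cc(O)cc(O)c1C(=O)O[C@H](C)CC=C | intermediate
21 | (2R)-pent-4-en-2-yl 2,4-bis(benzyloxy)-6-methylbenzoate | Cc1cc(OCc2ccccc2)cc(OCc2ccccc2)c1C(=O)O[C@H](C)CC=C | intermediate
22 | (2R)-pent-4-en-2-yl 2,4-bis(benzyloxy)-6-(lithiomethyl)benzoate | [Li]Cc1cc(OCc2ccccc2)cc(OCc2ccccc2)c1C(=O)O[C@H](C)CC=C | intermediate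
23 | (2R)-pent-4-en-2-yl 2,4-bis(benzyloxy)-6-[(4R)-4-(benzyloxy)-2-oxopentyl]benzoate | C[C@@H](OCc1ccccc1)CC(=O)Cc1cc(OCc2ccccc2)cc(OCc2ccccc2)c1C(=O)O[C@H](C)CC=C | intermediate
24 | (2R)-4-oxobutan-2-yl 2,4-bis(benzyloxy)-6-[(4R)-4-(benzyloxy)-2-oxopentyl]benzoate | C[C@@H](OCc1ccccc1)CC(=O)Cc1cc(OCc2ccccc2)cc(OCc2ccccc2)c1C(=O)O[C@H](C)CC=O | intermediate
25 | (3R)-3-({2,4-bis(benzyloxy)-6-[(4R)-4-(benzyloxy)-2-oxopentyl]benzoyl}oxy)butanoic acid | C[C@@H](OCc1ccccc1)CC(=O)Cc1cc(OCc2ccccc2)cc(OCc2ccccc2)c1C(=O)O[C@H](C)CC(=O)O | intermediate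
26 | hexabenzyl-protected hansforester I (name as in step 17) | C[C@H](Cc1cc(OCc2ccccc2)cc(OCc2ccccc2)c1C(=O)O[C@H](C)CC(=O)OCc1ccccc1)OC(=O)C[C@@H](C)OC(=O)c1c(OCc2ccccc2)cc(OCc2ccccc2)cc1CC(=O)C[C@@H](C)OCc1ccccc1 | intermediate
27 | hansforester I | C[C@H](Cc1cc(O)cc(O)c1C(=O)O[C@H](C)CC(=O)O)OC(=O)C[C@@H](C)OC(=O)c1c(O)cc(O)cc1CC(=O)C[C@@H](C)O | target

**Step count and risks**

Total step count: 18. Longest linear sequence: 10 steps (steps 1, 2, 3, 4, 6, 7, 8, 9, 17, 18).

Most likely to fail, step 6 (ester swap). The substrate rests as the C2–C3–C4 vinylogous acid, so loss of tert-butanol to the acylketene may be slow. The ketene may also be captured by the enol oxygen of a second molecule, or by traces of water with decarboxylation. The fallback sets out from 8 and comes back to the route at 14, forming the hindered ester at the alcohol carbon instead of the acyl carbon. Compound 8 is aromatized under the conditions of step 7 to tert-butyl 2,4-dihydroxy-6-[(2R)-2-(tert-butyldiphenylsilyloxy)propyl]benzoate F1. Both phenols are benzylated (BnBr, K2CO3, DMF) to tert-butyl 2,4-bis(benzyloxy)-6-[(2R)-2-(tert-butyldiphenylsilyloxy)propyl]benzoate F2. The tert-butyl ester is cleaved with Me3SiOTf and 2,6-lutidine to 2,4-bis(benzyloxy)-6-[(2R)-2-(tert-butyldiphenylsilyloxy)propyl]benzoic acid F3. This acid is coupled by Mitsunobu reaction (PPh3, DIAD) with benzyl (S)-3-hydroxybutanoate F4, itself made from sodium (S)-3-hydroxybutanoate and BnBr; inversion delivers the (R)-ester 14.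

Second, step 7 (aromatization). The electron-rich resorcylate may be iodinated and so consume the catalyst, oxygen transfer from DMSO may occur at C3 instead of elimination, or HI may erode the silyl ether. The fallback sets out from 12 and comes back at 13, and uses halogen atoms as temporary substituents in place of a catalytic dehydrogenation. Exhaustive bromination with spontaneous dehydrobromination (Br2, NaOAc, AcOH, rt), the classical route to dibromo-orsellinates, should give benzyl (3R)-3-({3,5-dibromo-2,4-dihydroxy-6-[(2R)-2-(tert-butyldiphenylsilyloxy)propyl]benzoyl}oxy)butanoate F5. Its two ring bromines are then removed by radical reduction (Bu3SnH, AIBN, toluene, 80 °C), which spares the benzyl ester, to give 13.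

Third, step 4 (annulation). Conjugate addition to the β-branched enoate may be slow and reversible, so that under the stoichiometric alkoxide γ-deprotonation of 5 and vinylogous loss of silyloxide outrun ring closure. The fallback sets out from 3 and comes back at 8, exchanging the roles of the two partners as in the classical malonate–enone route to dihydro-olivetolates. Wittig olefination of 3 with 1-(triphenylphosphoranylidene)propan-2-one gives (R,E)-6-(tert-butyldiphenylsilyloxy)hept-3-en-2-one F6. This enone, a far better acceptor than the enoate, takes up tert-butyl ethyl malonate under catalytic KOt-Bu to give 1-tert-butyl 3-ethyl 2-[(6R)-6-(tert-butyldiphenylsilyloxy)-2-oxoheptan-4-yl]propanedioate F7. With a full equivalent of KOt-Bu in t-BuOH the methyl ketone enolate closes onto the ethyl ester with loss of ethoxide, forming C1–C6 and C2–C3 and giving the same dione ester 8.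

**Further compounds**

F1 | step 6 | tert-butyl 2,4-dihydroxy-6-[(2R)-2-(tert-butyldiphenylsilyloxy)propyl]benzoate | CC(C)(C)OC(=O)c1c(O)cc(O)cc1C[C@@H](C)O[Si](c1ccccc1)(c1ccccc1)C(C)(C)C
F2 | step 6 | tert-butyl 2,4-bis(benzyloxy)-6-[(2R)-2-(tert-butyldiphenylsilyloxy)propyl]benzoate | CC(C)(C)OC(=O)c1c(OCc2ccccc2)cc(OCc2ccccc2)cc1C[C@@H](C)O[Si](c1ccccc1)(c1ccccc1)C(C)(C)C
F3 | step 6 | 2,4-bis(benzyloxy)-6-[(2R)-2-(tert-butyldiphenylsilyloxy)propyl]benzoic acid | OC(=O)c1c(OCc2ccccc2)cc(OCc2ccccc2)cc1C[C@@H](C)O[Si](c1ccccc1)(c1ccccc1)C(C)(C)C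
F4 | step 6 | benzyl (S)-3-hydroxybutanoate | C[C@H](O)CC(=O)OCc1ccccc1
F5 | step 7 | benzyl (3R)-3-({3,5-dibromo-2,4-dihydroxy-6-[(2R)-2-(tert-butyldiphenylsilyloxy)propyl]benzoyl}oxy)butanoate | C[C@H](CC(=O)OCc1ccccc1)OC(=O)c1c(O)c(Br)c(O)c(Br)c1C[C@@H](C)O[Si](c1ccccc1)(c1ccccc1)C(C)(C)C
F6 | step 4 | (R,E)-6-(tert-butyldiphenylsilyloxy)hept-3-en-2-one | CC(=O)/C=C/C[C@@H](C)O[Si](c1ccccc1)(c1ccccc1)C(C)(C)C
F7 | step 4 | 1-tert-butyl 3-ethyl 2-[(6R)-6-(tert-butyldiphenylsilyloxy)-2-oxoheptan-4-yl]propanedioate | CCOC(=O)C(C(=O)OC(C)(C)C)C(CC(C)=O)C[C@@H](C)O[Si](c1ccccc1)(c1ccccc1)C(C)(C)C
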